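**Retrosynthetic overview**

1. The target is a 19-membered macrocycle of four purchased arenes and has no stereocentre. Ring A carries OMe, ring B is the para-phenylene, ring C carries the free OH, ring D is the meta-phenylene; the links are two diaryl ethers (A–O–B, C–O–D) and two ethano bridges (D–CH2CH2–A, B–CH2CH2–C).
2. The macrocycle is closed last, at the bond between ring C and the CH2 of the ethano bridge that comes from ring B, by one-pot hydroboration and intramolecular B-alkyl Suzuki–Miyaura coupling; hydrogenolysis of one benzyl ether then gives the target.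
3. Enabling feature: the ring C carbon of this bond is para to the phenolic C–O and meta to the ether C–O, so it can be bought as the C–Br of 5-bromosalicylaldehyde. Its partner is the terminal CH2 of an ethano unit on ring B, i.e. the boron-bearing carbon after anti-Markovnikov hydroboration of a 4-(aryloxy)styrene.
4. The seco-compound is the union of two diaryl ethers, each made by Chan–Lam coupling and each carrying one vinyl group and one halide (C–O–D: bromide and vinyl; A–O–B: iodide and vinyl). The D–CH2CH2–A bridge is made by the same hydroboration/Suzuki logic intermolecularly, the I/Br difference ordering the two couplings.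
5. Order of ring formation: no carbocycle is built; only the 19-membered ring is formed (step 6).

Key step: step 6

**Route**

Step 1
Reactants: 1 5-bromo-2-hydroxybenzaldehyde
Product: 2 2-(benzyloxy)-5-bromobenzaldehyde
Conditions: BnBr, K2CO3, DMF, rt
Reagents that add atoms: benzyl bromide BrCc1ccccc1
Why: Williamson O-alkylation of the acidic salicylaldehyde phenoxide should be clean and masks the oxygen that ends as the free OH of ring C.

Step 2
Reactants: 2 2-(benzyloxy)-5-bromobenzaldehyde
Product: 4 2-(benzyloxy)-5-bromophenol, via aryl formate 3 (not isolated)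
Conditions: mCPBA, CH2Cl2, 0 °C to rt; aq. NaHCO3 wash; then K2CO3 (cat.), MeOH, rt
Reagents that add atoms: 3-chloroperoxybenzoic acid (mCPBA) OOC(=O)c1cccc(Cl)c1
Why: Baeyer–Villiger oxidation, in which the aryl group activated by the ortho benzyloxy group should migrate in preference to hydride, followed by mild methanolysis of the aryl formate, turns the CHO carbon into the phenol that will carry ring D.

Step 3
Reactants: 4 2-(benzyloxy)-5-bromophenol; 5 (3-vinylphenyl)boronic acid
Product: 6 1-(benzyloxy)-4-bromo-2-(3-vinylphenoxy)benzene
Conditions: Cu(OAc)2 (20 mol%), pyridine, 4 Å MS, CH2Cl2, O2 (1 atm), rt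
Reagents that add atoms: none
Why: Chan–Lam oxidative C–O coupling of a phenol with an arylboronic acid runs at room temperature, where the aryl bromide, the benzyl ether and the vinyl group should stay untouched.

Step 4
Reactants: 7 5-iodo-2-methoxyphenol; 8 (4-vinylphenyl)boronic acid
Product: 9 4-iodo-1-methoxy-2-(4-vinylphenoxy)benzene
Conditions: Cu(OAc)2 (20 mol%), pyridine, 4 Å MS, CH2Cl2, O2 (1 atm), rt
Reagents that add atoms: none
Why: The same Chan–Lam C–O coupling joins rings A and B; the aryl iodide should not react with copper acetate at room temperature and the styrene is carried in intact.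

Step 5
Reactants: 6 1-(benzyloxy)-4-bromo-2-(3-vinylphenoxy)benzene; 9 4-iodo-1-methoxy-2-(4-vinylphenoxy)benzene
Product: 11 1-(benzyloxy)-4-bromo-2-[3-[2-[4-methoxy-3-(4-vinylphenoxy)phenyl]ethyl]phenoxy]benzene, via alkyl-9-BBN borane 10 (not isolated)
Conditions: 6, 9-BBN dimer, THF, 0 °C to rt; then aq. K3PO4 (destroys residual B–H), 9 (slight excess), Pd(dppf)Cl2 (5 mol%), THF/DMF, rt
Reagents that add atoms: none
Why: In this intermolecular B-alkyl Suzuki–Miyaura coupling, 9-BBN places boron on the terminal carbon of the ring D styrene, and at room temperature Pd(dppf)Cl2 should insert into the C–I bond of 9 far faster than into the electron-rich C–Br bond para to the benzyloxy group, so the D–CH2CH2–A bridge forms while the bromide and the second vinyl group are kept for the ring closure.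

Step 6
Reactants: 11 1-(benzyloxy)-4-bromo-2-[3-[2-[4-methoxy-3-(4-vinylphenoxy)phenyl]ethyl]phenoxy]benzene
Product: 13 O-benzyl ether of the target macrocycle (benzyloxy on ring C), via alkyl-9-BBN borane 12 (not isolated)
Conditions: 9-BBN dimer, THF, rt; then syringe-pump addition over 12 h to Pd(OAc)2 (10 mol%), SPhos (20 mol%), aq. K3PO4, degassed THF, 65 °C, final concentration about 2 mM
Reagents that add atoms: none
Why: 9-BBN adds to the ring B styrene with boron on the terminal carbon; under aqueous K3PO4 the hydroxyborate transmetalates intramolecularly to the arylpalladium bromide formed when zerovalent palladium (generated from Pd(OAc)2 and SPhos) inserts into the ring C C–Br bond, and reductive elimination from the 20-membered aryl(alkyl)palladacycle forms the CH2–aryl bond. The closest known reaction type is the intramolecular B-alkyl Suzuki–Miyaura macrocyclization used for cyclophanes and other macrocycles under high dilution. The 19-membered ring is closed end to end, sp3 carbon to sp2 carbon, through the palladacycle; no smaller ring can form because the only C–Br and the only C–B bond sit at the two chain termini. No stereocentre is created. The step needs ring closure to beat oligomerization, which the slow addition into dilute catalyst, the two diaryl ether hinges and the ethano bridge already present between rings D and A (a chain that folds without strain) should secure. It also needs reductive elimination to beat beta-hydride elimination, which the bulky, electron-rich SPhos and the primary alkyl group favour, while the benzyl ether prevents phenoxide formation that would slow insertion into the C–Br bond.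

Step 7
Reactants: 13 O-benzyl ether of the target macrocycle
Product: 14 target macrocycle CNP0132125.0
Conditions: H2 (1 atm), Pd/C (10%), EtOAc/MeOH, rt
Reagents that add atoms: none
Why: Hydrogenolysis of the aryl benzyl ether should free the ring C phenol and leave the diaryl ethers, the aryl methyl ether and the saturated bridges unchanged.

**Compound list**

1 | 5-bromo-2-hydroxybenzaldehyde (5-bromosalicylaldehyde) | O=Cc1cc(Br)ccc1O | starting material
2 | 2-(benzyloxy)-5-bromobenzaldehyde | O=Cc1cc(Br)ccc1OCc1ccccc1 | intermediate
3 | 2-(benzyloxy)-5-bromophenyl formate | O=COc1cc(Br)ccc1OCc1ccccc1 | intermediate (not isolated)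
4 | 2-(benzyloxy)-5-bromophenol | Oc1cc(Br)ccc1OCc1ccccc1 | intermediate
5 | (3-vinylphenyl)boronic acid | OB(O)c1cccc(C=C)c1 | starting material
6 | 1-(benzyloxy)-4-bromo-2-(3-vinylphenoxy)benzene | C=Cc1cccc(Oc2cc(Br)ccc2OCc2ccccc2)c1 | intermediate
7 | 5-iodo-2-methoxyphenol | COc1ccc(I)cc1O | starting material
8 | (4-vinylphenyl)boronic acid | OB(O)c1ccc(C=C)cc1 | starting material
9 | 4-iodo-1-methoxy-2-(4-vinylphenoxy)benzene | COc1ccc(I)cc1Oc1ccc(C=C)cc1 | intermediate
10 | 9-[2-[3-[2-(benzyloxy)-5-bromophenoxy]phenyl]ethyl]-9-borabicyclo[3.3.1]nonane | Brc1ccc(OCc2ccccc2)c(Oc2cccc(CCB3C4CCCC3CCC4)c2)c1 | intermediate (not isolated)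
11 | 1-(benzyloxy)-4-bromo-2-[3-[2-[4-methoxy-3-(4-vinylphenoxy)phenyl]ethyl]phenoxy]benzene (seco-compound) | COc1ccc(CCc2cccc(Oc3cc(Br)ccc3OCc3ccccc3)c2)cc1Oc1ccc(C=C)cc1 | intermediate
12 | 9-[2-[4-[5-[2-[3-[2-(benzyloxy)-5-bromophenoxy]phenyl]ethyl]-2-methoxyphenoxy]phenyl]ethyl]-9-borabicyclo[3.3.1]nonane | COc1ccc(CCc2cccc(Oc3cc(Br)ccc3OCc3ccccc3)c2)cc1Oc1ccc(CCB2C3CCCC2CCC3)cc1 | intermediate (not isolated)
13 | O-benzyl ether of the target macrocycle (19-membered ring, benzyloxy on ring C) | COc1ccc2cc1Oc1ccc(cc1)CCc1ccc(OCc3ccccc3)c(c1)Oc1cccc(c1)CC2 | intermediate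
14 | target macrocycle CNP0132125.0 | COc1ccc2cc1Oc1ccc(cc1)CCc1ccc(O)c(c1)Oc1cccc(c1)CC2 | target

**Summary**

Total step count: 7. Longest linear sequence: 6 (steps 1, 2, 3, 5, 6, 7).

Steps most likely to fail:

Step 6. Intermolecular coupling may overtake ring closure, or the alkylborane or alkylpalladium may be lost by protodeboronation or beta-hydride elimination before the ring closes. Fallback: from 11, the same carbon–carbon bond is closed at the stilbene oxidation level by an intramolecular Mizoroki–Heck reaction (Pd(OAc)2, P(o-tol)3, K2CO3, DMF, 100 °C, about 2 mM). The arylpalladium from the ring C bromide should add to the terminal carbon of the ring B styrene, and syn beta-hydride elimination should give the macrocyclic E-stilbene benzyl ether F1. Hydrogenation (H2, Pd/C, EtOAc/MeOH) then saturates the stilbene and cleaves the benzyl ether in one operation, so the fallback returns to the route at 14.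

Step 5. Halide discrimination may be lost (insertion into a C–Br bond of 10 or 11 leading to oligomers), or the vinyl group of 9 may be consumed by residual borane or by a Heck pathway. Fallback: from 4, Chan–Lam coupling with (3-formylphenyl)boronic acid (Cu(OAc)2, pyridine, O2, CH2Cl2, rt) should give 3-[2-(benzyloxy)-5-bromophenoxy]benzaldehyde F2. Separately, 3-hydroxy-4-methoxybenzyl alcohol and PPh3·HBr (MeCN, reflux) give (3-hydroxy-4-methoxybenzyl)triphenylphosphonium bromide F3. A Wittig reaction of F2 with F3 (KOtBu in excess, THF, 0 °C to rt) should give 5-[2-[3-[2-(benzyloxy)-5-bromophenoxy]phenyl]ethenyl]-2-methoxyphenol F4 as an E/Z mixture. Diimide reduction (TsNHNH2, NaOAc, DME/H2O, reflux), which spares the aryl bromide and the benzyl ether, gives 5-[2-[3-[2-(benzyloxy)-5-bromophenoxy]phenyl]ethyl]-2-methoxyphenol F5. Chan–Lam coupling of F5 with 8 then installs ring B with its vinyl group and returns to the route at 11.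

Step 4. Protodeboronation or oxidative homocoupling of the styrenylboronic acid, or oligomerization of its vinyl group under copper and oxygen, may leave the ortho-substituted phenol unconverted. Fallback: from 7, nucleophilic aromatic substitution on 4-fluorobenzaldehyde (K2CO3, DMF, 110 °C) should give 4-(5-iodo-2-methoxyphenoxy)benzaldehyde F6. Wittig methylenation (Ph3PCH3Br, KOtBu, THF, 0 °C) then returns to the route at 9.

**Further compounds**

F1 | step 6 | macrocyclic E-stilbene benzyl ether (E double bond between rings B and C) | COc1ccc2cc1Oc1ccc(cc1)/C=C/c1ccc(OCc3ccccc3)c(c1)Oc1cccc(c1)CC2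
F2 | step 5 | 3-[2-(benzyloxy)-5-bromophenoxy]benzaldehyde | O=Cc1cccc(Oc2cc(Br)ccc2OCc2ccccc2)c1
F3 | step 5 | (3-hydroxy-4-methoxybenzyl)triphenylphosphonium bromide | COc1ccc(C[P+](c2ccccc2)(c2ccccc2)c2ccccc2)cc1O.[Br-]
F4 | step 5 | 5-[2-[3-[2-(benzyloxy)-5-bromophenoxy]phenyl]ethenyl]-2-methoxyphenol (E/Z mixture) | COc1ccc(C=Cc2cccc(Oc3cc(Br)ccc3OCc3ccccc3)c2)cc1O
F5 | step 5 | 5-[2-[3-[2-(benzyloxy)-5-bromophenoxy]phenyl]ethyl]-2-methoxyphenol | COc1ccc(CCc2cccc(Oc3cc(Br)ccc3OCc3ccccc3)c2)cc1O
F6 | step 4 | 4-(5-iodo-2-methoxyphenoxy)benzaldehyde | COc1ccc(I)cc1Oc1ccc(C=O)cc1
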